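**Strategy.** Numbering follows the decalin of the target (ring A: C1–C5, C10; ring B: C5–C10; Br on C3). Everything rests on the C5–C10 ring-fusion bond, made from an open-chain bromo keto-aldehyde by a chiral-amine-catalysed Michael addition that is followed in the same flask by aldol condensation: C10, the α-carbon of aldehyde C9, adds to C5, the β-carbon of the C7 enone (ring A); C8 then condenses with C9 (ring B), giving the trans-decalin enone. The step exploits the quaternary, methyl-bearing C10 next to C9 and the 1,3-relationship C5/C7 in ring B. The C3 bromide is set earlier by aldehyde α-bromination; C9 and C8 follow by conjugate addition and enolate trapping.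

Key step: step 7

Remark: names of cyclic compounds use the target numbering (C11–C13 and C16 = oxobutyl chain on C9, C14/C15 = vinyl on C8); β is the face of the C10 methyl group, α the face of H-5. The sense of induction in steps 2 and 7 is fixed by choosing the appropriate antipode of the amine catalyst.

Step 1
Reactants: 1 methyl 3,3-dimethylpent-4-enoate
Product: 2 3,3-dimethylpent-4-enal
Conditions: DIBAL-H (1.05 equiv), CH2Cl2, −78 °C; Rochelle salt work-up
Reagents that add atoms: none
Why: At −78 °C DIBAL-H adds once to the ester and the tetrahedral aluminium hemiacetal survives until work-up, so the aldehyde is released without over-reduction (partial ester reduction).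

Step 2
Reactants: 2 3,3-dimethylpent-4-enal
Product: 4 (R)-2-bromo-3,3-dimethylpent-4-en-1-ol, via bromo aldehyde 3 (not isolated)
Conditions: NBS (1.05 equiv), diarylprolinol trimethylsilyl ether (10 mol%, antipode that gives the R-bromide), CH2Cl2, −40 °C; then NaBH4, MeOH, −40 to 0 °C
Reagents that add atoms: N-bromosuccinimide (O=C1CCC(=O)N1Br)
Why: Enamine catalysis (organocatalytic aldehyde α-bromination): the bulky diarylsilyloxymethyl group shields one face of the E-enamine so that NBS delivers bromine to the other face and sets C3 under catalyst control, and immediate NaBH4 reduction converts the configurationally labile α-bromo aldehyde into the stable bromohydrin while the neopentyl vinyl group is too unreactive to compete for Br+.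

Step 3
Reactants: 5 methacrolein
Product: 6 2-(1-bromopropan-2-yl)-1,3-dioxolane (racemic)
Conditions: HBr (gas), CH2Cl2, 0 °C; then ethylene glycol, TsOH (cat.), 25 °C
Reagents that add atoms: hydrogen bromide (Br); ethane-1,2-diol (OCCO)
Why: Conjugate addition of HBr to the enal followed by acid-catalysed acetalization gives the masked β-bromo aldehyde (hydrobromination/acetal formation); its stereocentre is racemic on purpose because it is erased at the enamine stage of step 7.

Step 4
Reactants: 4 (R)-2-bromo-3,3-dimethylpent-4-en-1-ol; 6 2-(1-bromopropan-2-yl)-1,3-dioxolane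
Product: 8 2-[(5S)-5-bromo-6,6-dimethyloct-7-en-2-yl]-1,3-dioxolane (both epimers at the methyl-bearing carbon), via triflate 7 (not isolated)
Conditions: 4, Tf2O, 2,6-lutidine, CH2Cl2, −78 °C; then the Grignard reagent of 6 (Mg, THF, 25 °C), Li2CuCl4 (5 mol%), THF, −78 to −20 °C
Reagents that add atoms: none
Why: Copper-catalysed sp3–sp3 cross-coupling of a primary alkyl triflate with a primary Grignard reagent should occur at C2 far faster than any reaction at the neopentyl-type secondary bromide, so the C3 stereocentre, which is not a reacting centre, is retained.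

Step 5
Reactants: 8 2-[(5S)-5-bromo-6,6-dimethyloct-7-en-2-yl]-1,3-dioxolane; 9 pent-1-en-3-one
Product: 10 (4E,7S)-7-bromo-10-(1,3-dioxolan-2-yl)-6,6-dimethylundec-4-en-3-one
Conditions: Hoveyda–Grubbs second-generation catalyst (5 mol%), 9 (4 equiv), CH2Cl2, 40 °C
Reagents that add atoms: none
Why: Olefin cross-metathesis pairs the vinyl group on the quaternary carbon, which cannot homodimerize, with the electron-poor enone partner and should give the E-enone, the only other functional groups being inert acetal and alkyl bromide.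

Step 6
Reactants: 10 (4E,7S)-7-bromo-10-(1,3-dioxolan-2-yl)-6,6-dimethylundec-4-en-3-one
Product: 11 (5S,7E)-5-bromo-2,6,6-trimethyl-9-oxoundec-7-enal
Conditions: 1 M HCl, THF, 25 °C
Reagents that add atoms: water (O)
Why: Acid-catalysed acetal hydrolysis frees the α-branched aldehyde without touching the enone or the secondary bromide; the epimeric mixture at the α-carbon is of no consequence.

Step 7
Reactants: 11 (5S,7E)-5-bromo-2,6,6-trimethyl-9-oxoundec-7-enal
Product: 13 (4aR,7S,8aR)-7-bromo-3,4a,8,8-tetramethyl-4a,5,6,7,8,8a-hexahydronaphthalen-2(1H)-one (3β-Br, 5α-H, 10β-CH3), via keto-aldehyde 12 (not isolated)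
Conditions: 9-amino-9-deoxy-epi-quinine (20 mol%; or its pseudo-enantiomer, whichever gives the 5α,10β series), TFA (40 mol%), toluene, 25–40 °C; then TsOH·H2O (10 mol%), 80 °C
Reagents that add atoms: none
Why: The primary amine condenses with aldehyde C9 to the enamine (C9=C10), whose C10 adds to C5 of the E-enone (activated as its iminium ion) in a 6-exo-trig Michael addition that closes ring A and creates the C5–C10 bond; hydrolysis gives keto-aldehyde 12. On warming with acid the ethyl ketone enolizes towards C8, which attacks the neopentyl aldehyde C9 (six-membered, enol-exo aldol) and dehydrates, closing ring B as the C8=C9 enone. The closest known reaction type is the enamine-mediated Robinson annulation of α,α-disubstituted aldehydes with vinyl ketones, used here in its intramolecular, amine-catalysed form. C10 and C5 are set together in a chair transition state with the enone arm and the enamine carbon C9 equatorial and the C10 methyl axial, which makes C6 and C9 trans (5α-H, 10β-CH3); the catalyst's stereocentres select the enamine face and thus the chair in which the C3 bromide is equatorial (3β), and both C10 epimers of 11 converge through the common enamine. The step needs chemoselective enamine formation at the aldehyde, trans selectivity from the chair, and regioselective aldol closure, which is secured because C8 is the only enolizable carbon that can reach C9 in a six-membered ring.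

Step 8
Reactants: 13 (4aR,7S,8aR)-7-bromo-3,4a,8,8-tetramethyl-4a,5,6,7,8,8a-hexahydronaphthalen-2(1H)-one; 14 2-(2-bromoethyl)-2-methyl-1,3-dioxolane
Product: 16 3β-bromo-8β-(1-hydroxyethyl)-4,4,8α,10β-tetramethyl-9α-[2-(2-methyl-1,3-dioxolan-2-yl)ethyl]-5α-decalin-7-one (carbinol epimers), via bromomagnesium enolate 15 (not isolated)
Conditions: Grignard reagent of 14 (Mg, THF, 25 °C), CuBr·SMe2 (20 mol%), THF, −40 °C; then MeCHO, −78 °C; aq. NH4Cl
Reagents that add atoms: acetaldehyde (CC=O)
Why: Copper-catalysed 1,4-addition of the Grignard reagent to the enone occurs axially at C9 from the α-face, anti to the axial C10 methyl group, and the resulting bromomagnesium enolate is trapped by acetaldehyde at C8 from the β-face, anti to the new C9 chain (tandem conjugate addition–aldol), which sets C9 and C8 and leaves the carbinol centre undefined because it is removed in step 9.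

Step 9
Reactants: 16 3β-bromo-8β-(1-hydroxyethyl)-4,4,8α,10β-tetramethyl-9α-[2-(2-methyl-1,3-dioxolan-2-yl)ethyl]-5α-decalin-7-one
Product: 17 3β-bromo-8β-ethenyl-4,4,8α,10β-tetramethyl-9α-[2-(2-methyl-1,3-dioxolan-2-yl)ethyl]-5α-decalin-7-one
Conditions: Burgess reagent, toluene, 60 °C
Reagents that add atoms: none
Why: The Burgess reagent dehydrates the secondary alcohol by syn-elimination of its sulfamate ester, and since the only β-hydrogens are on the methyl group (C8 is quaternary) the terminal vinyl group must form, under neutral conditions that avoid retro-aldol cleavage.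

Step 10
Reactants: 17 3β-bromo-8β-ethenyl-4,4,8α,10β-tetramethyl-9α-[2-(2-methyl-1,3-dioxolan-2-yl)ethyl]-5α-decalin-7-one
Product: 18 p-toluenesulfonylhydrazone of ketone 17 (at C7)
Conditions: TsNHNH2, MeOH, 60 °C
Reagents that add atoms: p-toluenesulfonyl hydrazide (Cc1ccc(cc1)S(=O)(=O)NN)
Why: Condensation of the ketone with tosylhydrazide gives the hydrazone (hydrazone formation), the ketal, bromide and alkene being inert under these nearly neutral conditions.

Step 11
Reactants: 18 p-toluenesulfonylhydrazone of ketone 17
Product: 19 3β-bromo-8β-ethenyl-4,4,8α,10β-tetramethyl-9α-[2-(2-methyl-1,3-dioxolan-2-yl)ethyl]-5α-decalin (ethylene ketal of the target)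
Conditions: catecholborane, CHCl3, 0 to 25 °C; then NaOAc·3H2O, 60 °C
Reagents that add atoms: none
Why: Hydride addition from catecholborane to the tosylhydrazone followed by acetate-induced elimination of sulfinate gives a diazene that loses N2 to leave the CH2 group (reductive deoxygenation of a tosylhydrazone), a mild alternative to Wolff–Kishner conditions that spares the secondary bromide and the vinyl group.

Step 12
Reactants: 19 ethylene ketal of the target
Product: 20 4-[(1R,2R,4aR,6S,8aR)-6-bromo-2-ethenyl-2,5,5,8a-tetramethyldecahydronaphthalen-1-yl]butan-2-one (target, CNP0189852.2)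
Conditions: 1 M HCl, THF, 25 °C
Reagents that add atoms: water (O)
Why: Mild aqueous acid hydrolyses the dioxolane to the methyl ketone (ketal hydrolysis) without affecting the bromide, the vinyl group or any stereocentre.

**Compound list**

1 | methyl 3,3-dimethylpent-4-enoate | C=CC(C)(C)CC(=O)OC | starting material
2 | 3,3-dimethylpent-4-enal | C=CC(C)(C)CC=O | intermediate
3 | (R)-2-bromo-3,3-dimethylpent-4-enal | C=CC(C)(C)[C@@H](Br)C=O | intermediate
4 | (R)-2-bromo-3,3-dimethylpent-4-en-1-ol | C=CC(C)(C)[C@@H](Br)CO | intermediate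
5 | methacrolein (2-methylprop-2-enal) | C=C(C)C=O | starting material
6 | 2-(1-bromopropan-2-yl)-1,3-dioxolane (racemic) | CC(CBr)C1OCCO1 | intermediate
7 | (R)-2-bromo-3,3-dimethylpent-4-en-1-yl trifluoromethanesulfonate | C=CC(C)(C)[C@@H](Br)COS(=O)(=O)C(F)(F)F | intermediate
8 | 2-[(5S)-5-bromo-6,6-dimethyloct-7-en-2-yl]-1,3-dioxolane (both epimers at the methyl-bearing carbon) | C=CC(C)(C)[C@@H](Br)CCC(C)C1OCCO1 | intermediate
9 | pent-1-en-3-one (ethyl vinyl ketone) | C=CC(=O)CC | starting material
10 | (4E,7S)-7-bromo-10-(1,3-dioxolan-2-yl)-6,6-dimethylundec-4-en-3-one (C10 epimers) | CCC(=O)/C=C/C(C)(C)[C@@H](Br)CCC(C)C1OCCO1 | intermediate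
11 | (5S,7E)-5-bromo-2,6,6-trimethyl-9-oxoundec-7-enal (C2 epimers) | CCC(=O)/C=C/C(C)(C)[C@@H](Br)CCC(C)C=O | intermediate
12 | 4-bromo-1,3,3-trimethyl-2-(2-oxobutyl)cyclohexane-1-carbaldehyde, target configuration 3β-Br, 5α-H, 10β-CH3 (oxobutyl cis to Br, trans to CHO) | CCC(=O)C[C@H]1C(C)(C)[C@@H](Br)CC[C@]1(C)C=O | intermediate
13 | (4aR,7S,8aR)-7-bromo-3,4a,8,8-tetramethyl-4a,5,6,7,8,8a-hexahydronaphthalen-2(1H)-one (3β-Br, 5α-H, 10β-CH3, C8=C9 enone with C7 ketone) | O=C1C[C@H]2C(C)(C)[C@@H](Br)CC[C@]2(C)C=C1C | intermediate
14 | 2-(2-bromoethyl)-2-methyl-1,3-dioxolane | CC1(CCBr)OCCO1 | starting material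
15 | bromomagnesium C7 enolate (C7=C8) of the 9α-alkylated ketone | CC1=C(O[Mg]Br)C[C@H]2C(C)(C)[C@@H](Br)CC[C@]2(C)[C@@H]1CCC3(C)OCCO3 | intermediate
16 | 3β-bromo-8β-(1-hydroxyethyl)-4,4,8α,10β-tetramethyl-9α-[2-(2-methyl-1,3-dioxolan-2-yl)ethyl]-5α-decalin-7-one (carbinol epimers) | CC(O)[C@@]1(C)C(=O)C[C@H]2C(C)(C)[C@@H](Br)CC[C@]2(C)[C@@H]1CCC3(C)OCCO3 | intermediate
17 | 3β-bromo-8β-ethenyl-4,4,8α,10β-tetramethyl-9α-[2-(2-methyl-1,3-dioxolan-2-yl)ethyl]-5α-decalin-7-one | C=C[C@@]1(C)C(=O)C[C@H]2C(C)(C)[C@@H](Br)CC[C@]2(C)[C@@H]1CCC3(C)OCCO3 | intermediate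
18 | p-toluenesulfonylhydrazone of 17 at C7 | C=C[C@@]1(C)C(=NNS(=O)(=O)c3ccc(C)cc3)C[C@H]2C(C)(C)[C@@H](Br)CC[C@]2(C)[C@@H]1CCC4(C)OCCO4 | intermediate
19 | 3β-bromo-8β-ethenyl-4,4,8α,10β-tetramethyl-9α-[2-(2-methyl-1,3-dioxolan-2-yl)ethyl]-5α-decalin | C=C[C@@]1(C)CC[C@H]2C(C)(C)[C@@H](Br)CC[C@]2(C)[C@@H]1CCC3(C)OCCO3 | intermediate
20 | 4-[(1R,2R,4aR,6S,8aR)-6-bromo-2-ethenyl-2,5,5,8a-tetramethyldecahydronaphthalen-1-yl]butan-2-one | C=C[C@@]1(C)CC[C@H]2C(C)(C)[C@@H](Br)CC[C@]2(C)[C@@H]1CCC(C)=O | target

**Step count and risks**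

Total step count: 12. Longest linear sequence: 11 steps (1 → 2 → 4 → 8 → 10 → 11 → 13 → 16 → 17 → 18 → 19 → 20); step 3 is a one-step branch.

Steps most likely to fail:

1. Step 7 (key step). The enamine may be too hindered to reach the neopentyl C5, so that C–C bond formation between two congested centres is slow. The catalyst may also fail to override the weak conformational bias of the C3 bromide, so that the wrong ring-fusion diastereomer forms. Fallback (radical ring closure): it sets out from 4 and returns at 13. Triflate 7 is alkylated with the lithium enolate of 1,1-dimethoxypropan-2-one (LDA, THF/DMPU) to give (5S)-5-bromo-1,1-dimethoxy-6,6-dimethyloct-7-en-2-one F1. Wittig methylenation (Ph3P=CH2) gives (5S)-5-bromo-2-(dimethoxymethyl)-6,6-dimethylocta-1,7-diene F2. Cross-metathesis with 9 gives (4E,7S)-7-bromo-10-(dimethoxymethyl)-6,6-dimethylundeca-4,10-dien-3-one F3. Fe(acac)3/PhSiH3 in EtOH transfers a hydrogen atom to the 1,1-disubstituted alkene, and the tertiary C10 radical closes ring A by 6-exo conjugate addition to C5, giving the dimethyl acetal of keto-aldehyde 12, F4. The ring-fusion diastereomers would be separated at this stage. Aqueous acid then frees 12, which is condensed to 13 as in step 7.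

2. Step 8. Conjugate addition at C9, next to the quaternary C10, may be slow, and the aldol trapping may occur on the wrong face of the enolate (syn to the C9 chain), giving the C8 epimer. Fallback (stepwise trapping with a vinyl cation equivalent): it sets out from 13 and returns at 17. The copper-catalysed addition is run with TMSCl to isolate the trimethylsilyl enol ether (C7=C8) of the 9α-alkylated ketone F5. MeLi regenerates the lithium enolate, which adds to phenyl vinyl sulfoxide to give the 8β-[2-(phenylsulfinyl)ethyl] ketone F6. Heating in toluene (110 °C) eliminates the sulfoxide and gives 17.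

3. Step 5. Metathesis of the vinyl group next to the quaternary C4 may stall, leaving self-metathesis of the enone partner as the main process. Fallback (ozonolysis and olefination): it sets out from 8 and returns at 10. Ozonolysis of the only alkene (O3, CH2Cl2, −78 °C; PPh3) gives (3S)-3-bromo-6-(1,3-dioxolan-2-yl)-2,2-dimethylheptanal F7, which has no α-hydrogen and cannot eliminate HBr. Horner–Wadsworth–Emmons reaction with dimethyl (2-oxobutyl)phosphonate (LiCl, DBU, MeCN) gives 10.

Further compounds
F1 | step 7 | (5S)-5-bromo-1,1-dimethoxy-6,6-dimethyloct-7-en-2-one | C=CC(C)(C)[C@@H](Br)CCC(=O)C(OC)OC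
F2 | step 7 | (5S)-5-bromo-2-(dimethoxymethyl)-6,6-dimethylocta-1,7-diene | C=CC(C)(C)[C@@H](Br)CCC(=C)C(OC)OC
F3 | step 7 | (4E,7S)-7-bromo-10-(dimethoxymethyl)-6,6-dimethylundeca-4,10-dien-3-one | CCC(=O)/C=C/C(C)(C)[C@@H](Br)CCC(=C)C(OC)OC
F4 | step 7 | dimethyl acetal of keto-aldehyde 12 (3β-Br, 5α-H, 10β-CH3) | CCC(=O)C[C@H]1C(C)(C)[C@@H](Br)CC[C@]1(C)C(OC)OC
F5 | step 8 | trimethylsilyl enol ether (C7=C8) of the 9α-alkylated ketone | CC1=C(O[Si](C)(C)C)C[C@H]2C(C)(C)[C@@H](Br)CC[C@]2(C)[C@@H]1CCC3(C)OCCO3
F6 | step 8 | 3β-bromo-4,4,8α,10β-tetramethyl-9α-[2-(2-methyl-1,3-dioxolan-2-yl)ethyl]-8β-[2-(phenylsulfinyl)ethyl]-5α-decalin-7-one | O=S(CC[C@@]1(C)C(=O)C[C@H]2C(C)(C)[C@@H](Br)CC[C@]2(C)[C@@H]1CCC3(C)OCCO3)c4ccccc4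
F7 | step 5 | (3S)-3-bromo-6-(1,3-dioxolan-2-yl)-2,2-dimethylheptanal | O=CC(C)(C)[C@@H](Br)CCC(C)C1OCCO1
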